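Ring B is disconnected at C8–C9 and C9–C10. The quaternary carbon C9 has C8 (CHCH3) and the ring-fusion carbon C10 as neighbours, and each would be β to a carbonyl at C6 (via C7 and via C5). C9 can therefore come from the CH2 of dimethyl malonate and bridge the two alkene termini of a cross-conjugated dienone. This dienone is the (E)-propenyl ketone of 6,6-dimethylcyclohexene, in which ring A and the gem-dimethyl carbon C4 are already in place. One flask forms both bonds, closes ring B and sets C8, C10 and C5. Later C6 delivers the 5-ene, the equatorial ester becomes C11 with the arene, the axial ester the C9 methyl; the aminoquinone comes last.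

Key step: step 4

Numbering: ring A is C1–C2–C3–C4–C5–C10 and ring B is C5–C6–C7–C8–C9–C10. C4 carries two methyl groups and C8 one. C9 carries a methyl group and C11, the CH2 that links to the quinone. In the quinone, C1' and C4' are the carbonyls, C2' is the oxygenated carbon next to C3', C3' bears C11, C5' is the second heteroatom-bearing carbon and C6' is CH.

Assumption: the quinidine-derived 9-amino-9-deoxy-epi-quinidine is taken to direct malonate to the C8 face that gives 8S; if the sense is opposite, the quinine-derived pseudoenantiomer is used and nothing else changes.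

Step 1
Reactants: 1 2,2-dimethylcyclohexan-1-one
Product: 2 (E)-N'-(2,2-dimethylcyclohexylidene)-2,4,6-triisopropylbenzenesulfonohydrazide
Conditions: 2,4,6-(i-Pr)3C6H2SO2NHNH2, cat. HCl, MeOH, rt
Reagents that add atoms: 2,4,6-triisopropylbenzenesulfonohydrazide, CC(C)c1cc(C(C)C)c(S(=O)(=O)NN)c(C(C)C)c1
Why: Acid-catalysed hydrazone condensation, in which the sulfonamide nitrogen settles anti to the quaternary carbon and so syn to the only CH2 that can be deprotonated next.

Step 2
Reactants: 2 trisylhydrazone of step 1; 3 (E)-but-2-enal (crotonaldehyde)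
Product: 5 (E)-1-(6,6-dimethylcyclohex-1-en-1-yl)but-2-en-1-ol (racemic), via 6,6-dimethylcyclohex-1-enyllithium 4 (not isolated)
Conditions: n-BuLi (2.2 equiv), THF, −78 → 0 °C; then 3, −78 °C; H2O
Reagents that add atoms: none
Why: Shapiro reaction, in which double deprotonation (N–H and the sole α-CH2) and loss of sulfinate and N2 give one regiodefined vinyllithium that adds 1,2 to the enal; the carbinol centre forms as a racemate and is erased in step 3.

Step 3
Reactants: 5 dienol of step 2
Product: 6 (E)-1-(6,6-dimethylcyclohex-1-en-1-yl)but-2-en-1-one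
Conditions: activated MnO2 (excess), CH2Cl2, rt
Reagents that add atoms: none
Why: Allylic alcohol oxidation with MnO2, which is selective for the doubly allylic carbinol and leaves the (E)-alkene untouched.

Step 4
Reactants: 6 cross-conjugated dienone; 7 dimethyl malonate (1.5 equiv)
Product: 9 dimethyl (2S,4aS,8aR)-2,5,5-trimethyl-4-oxooctahydronaphthalene-1,1(2H)-dicarboxylate (5S,8S,10R; trans-fused), via mono-Michael adduct 8 (not isolated)
Conditions: 9-amino-9-deoxy-epi-quinidine (20 mol %), CF3CO2H (40 mol %), toluene, rt to 40 °C; then DBU (60 mol %), same flask, rt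
Reagents that add atoms: none
Why: Condensation of the catalyst NH2 group with the C6 carbonyl gives an iminium ion conjugated to both alkenes, its nitrogen substituent turns away from the crowded C4/C5 side and sits over the propenyl arm, and the malonate, bound to the protonated quinuclidine, bonds to C8 on the face the catalyst leaves open, which sets C8 (S) and gives 8. The malonate carbon of 8 is deprotonated once more and bonds to C10 of the acylcyclohexene arm, a 6-endo-trig Michael ring closure (enolate exocyclic) that completes ring B through a chair with the C8 methyl and the C10–C1 bond equatorial, so C10 (R) is controlled by C8 and ends cis to it across C9. DBU drives this slower second addition and keeps it and the protonation at C5 reversible, so C5 (S) settles under thermodynamic control as the trans ring fusion and is in any case erased in step 6. The closest known reaction type is the organocatalytic [5+1] double Michael addition of active methylene compounds to divinyl ketones under cinchona-derived primary amine salts, the asymmetric form of the long-known base-mediated double Michael addition of malonates to cross-conjugated dienones. The step needs site selectivity (C8 before C10), which the substrate secures because the propenyl arm is unbranched at C7 and open at C8 while the ring arm is branched at C5 and shielded by C4, and enantioface selectivity at C8, which the catalyst provides. C9 is not yet a stereocentre, since both of its ester groups are the same.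

Step 5
Reactants: 9 keto diester
Product: 10 dimethyl (2S,4S,4aS,8aR)-4-hydroxy-2,5,5-trimethyloctahydronaphthalene-1,1(2H)-dicarboxylate (6S; axial OH, trans to H-5)
Conditions: LiBH(s-Bu)3, THF, −78 °C; then H2O2, aq NaOH, 0 °C
Reagents that add atoms: none
Why: Diastereoselective ketone reduction with a bulky trialkylborohydride, in which the axial C4 methyl blocks the axial trajectory so that hydride arrives equatorially on the face of H-5 and sets C6 (S) with an axial hydroxyl, while the esters survive and no C5 enolate, which could reopen ring B by retro-Michael reaction, is ever generated.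

Step 6
Reactants: 10 axial alcohol
Product: 11 dimethyl (2S,8aR)-2,5,5-trimethyl-3,5,6,7,8,8a-hexahydronaphthalene-1,1(2H)-dicarboxylate (5-ene)
Conditions: POCl3, pyridine, 0 → 60 °C
Reagents that add atoms: none
Why: Anti-periplanar E2 dehydration of the axial dichlorophosphate, in which H-5 and axial H-7 are both trans-diaxial to the leaving group but loss of H-5 should prevail because it gives the trisubstituted alkene and relieves the syn-axial contact with the C4 methyl, as in the dehydration of axial 6-hydroxy steroids to 5-enes.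

Step 7
Reactants: 11 alkene diester
Product: 12 methyl (1S,2S,8aR)-1-formyl-2,5,5-trimethyl-1,2,3,5,6,7,8,8a-octahydronaphthalene-1-carboxylate (equatorial CHO = C11, axial CO2Me)
Conditions: i-Bu2AlH (1.1 equiv), toluene, −78 °C; MeOH, then aq potassium sodium tartrate
Reagents that add atoms: none
Why: Partial reduction of one ester of a malonate with i-Bu2AlH, whose aluminium hemiacetal is chelated by the second ester and survives until work-up; group selection sets C9 (S) because the equatorial ester projects away from the bicycle whereas the axial one lies over ring B next to axial H-7 and the C5=C6 π face.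

Step 8
Reactants: 12 aldehyde ester; 13 1,2,4,5-tetramethoxybenzene
Product: 15 methyl (1S,2S,8aR)-1-[hydroxy(2,3,5,6-tetramethoxyphenyl)methyl]-2,5,5-trimethyl-1,2,3,5,6,7,8,8a-octahydronaphthalene-1-carboxylate (both C11 epimers), via 2,3,5,6-tetramethoxyphenyllithium 14 (not isolated)
Conditions: 13, n-BuLi, THF, 0 °C → rt; then 12, −78 → −40 °C; AcOH, −78 °C
Reagents that add atoms: none
Why: Directed ortho-lithiation between two methoxy groups followed by 1,2-addition of the aryllithium to the aldehyde, which is far more electrophilic than the neopentyl ester; C11 forms as an epimer mixture that is irrelevant because its oxygen leaves in step 11, and the cold acidic quench forestalls a retro-aldol reaction.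

Step 9
Reactants: 15 hydroxy ester
Product: 16 [(1R,2S,8aR)-1-(hydroxymethyl)-2,5,5-trimethyl-1,2,3,5,6,7,8,8a-octahydronaphthalen-1-yl](2,3,5,6-tetramethoxyphenyl)methanol (both C11 epimers)
Conditions: LiAlH4, THF, 0 °C → reflux
Reagents that add atoms: none
Why: LiAlH4 ester reduction, which removes the carbonyl that made a retro-aldol cleavage possible and touches no stereocentre (the C9 descriptor changes through priorities only).

Step 10
Reactants: 16 1,3-diol
Product: 17 six-membered cyclic thionocarbonate (1,3-dioxane-2-thione) of diol 16, spiro at C9 (9R,8S,10R; both C11 epimers)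
Conditions: 1,1'-thiocarbonyldiimidazole, DMAP (cat.), toluene, 100 °C
Reagents that add atoms: 1,1'-thiocarbonyldiimidazole, S=C(n1ccnc1)n1ccnc1
Why: Thiocarbonyl transfer, in which the primary alcohol is acylated first and the crowded benzylic hydroxyl then closes the ring intramolecularly, so that this alcohol need not be derivatised intermolecularly under strong base.

Step 11
Reactants: 17 cyclic thionocarbonate
Product: 19 [(1S,2S,8aR)-2,5,5-trimethyl-1-(2,3,5,6-tetramethoxybenzyl)-1,2,3,5,6,7,8,8a-octahydronaphthalen-1-yl]methanol, via S-tributylstannyl thiocarbonate 18 (not isolated)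
Conditions: n-Bu3SnH, AIBN (cat.), toluene, 110 °C; then aq NaOH, THF/MeOH, rt
Reagents that add atoms: none
Why: Barton–McCombie deoxygenation in its cyclic thionocarbonate form, in which the stannyl radical adds to sulfur, the adduct fragments at the C11–O bond towards the secondary benzylic radical rather than the primary one, hydrogen transfer gives the C11 methylene, and hydroxide then frees the primary alcohol.

Step 12
Reactants: 19 neopentyl alcohol
Product: 20 (1S,2S,8aR)-2,5,5-trimethyl-1-(2,3,5,6-tetramethoxybenzyl)-1,2,3,5,6,7,8,8a-octahydronaphthalene-1-carbaldehyde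
Conditions: Dess–Martin periodinane, CH2Cl2, rt
Reagents that add atoms: none
Why: Dess–Martin oxidation of a primary alcohol to a non-enolisable aldehyde, mild enough for the aryl ethers and the trisubstituted alkene.

Step 13
Reactants: 20 axial aldehyde
Product: 22 3-{[(1R,2S,8aS)-1,2,5,5-tetramethyl-1,2,3,5,6,7,8,8a-octahydronaphthalen-1-yl]methyl}-1,2,4,5-tetramethoxybenzene, via aldehyde hydrazone 21 (not isolated)
Conditions: N2H4·H2O, KOH, diethylene glycol, 130 °C, then 200 °C, under Ar
Reagents that add atoms: none
Why: Wolff–Kishner reduction (Huang-Minlon procedure), the classical conversion of a hindered, non-enolisable angular formyl group into a methyl group, which leaves the quaternary C9, the unactivated alkene and the aryl methyl ethers alone.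

Step 14
Reactants: 22 tetramethoxyarene
Product: 23 2,5-dimethoxy-3-{[(1R,2S,8aS)-1,2,5,5-tetramethyl-1,2,3,5,6,7,8,8a-octahydronaphthalen-1-yl]methyl}cyclohexa-2,5-diene-1,4-dione
Conditions: (NH4)2Ce(NO3)6, MeCN/H2O, 0 °C
Reagents that add atoms: water, O
Why: Oxidative demethylation of a 1,4-dimethoxyarene to the para-quinone, in which the local mirror plane through C3' and C6' makes the two para pairs equivalent so that one 2,5-dimethoxyquinone results, and the hindered alkene is not attacked.

Step 15
Reactants: 23 dimethoxyquinone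
Product: 24 2-hydroxy-5-methoxy-3-{[(1R,2S,8aS)-1,2,5,5-tetramethyl-1,2,3,5,6,7,8,8a-octahydronaphthalen-1-yl]methyl}cyclohexa-2,5-diene-1,4-dione
Conditions: KOH, MeOH/H2O, rt; then dilute HCl, 0 °C
Reagents that add atoms: potassium hydroxide, [K+].[OH-]
Why: Addition–elimination of hydroxide on a vinylogous ester, in which the C2' methoxy group, twisted out of conjugation by the C11 substituent, is the less stabilised one and is exchanged first, as is usual for 3-alkyl-2,5-dimethoxybenzoquinones, and the hydroxyquinone anion then resists a second attack.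

Step 16
Reactants: 24 hydroxy methoxy quinone; 25 3-methylbutan-1-amine (isopentylamine, 3 equiv)
Product: 26 nakijiquinone M
Conditions: 25, EtOH, rt; aq citric acid wash
Reagents that add atoms: none
Why: Addition–elimination of the primary amine at the unhindered C5' turns the remaining vinylogous ester into the vinylogous amide, the standard aminolysis of 2-hydroxy-5-methoxyquinones, and affects no stereocentre.

Compound list
1 | 2,2-dimethylcyclohexan-1-one | CC1(C)CCCCC1=O | starting material
2 | (E)-N'-(2,2-dimethylcyclohexylidene)-2,4,6-triisopropylbenzenesulfonohydrazide | CC(C)c1cc(C(C)C)c(S(=O)(=O)N/N=C2\CCCCC2(C)C)c(C(C)C)c1 | intermediate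
3 | (E)-but-2-enal | C/C=C/C=O | starting material
4 | 6,6-dimethylcyclohex-1-enyllithium | [Li]C1=CCCCC1(C)C | intermediate
5 | (E)-1-(6,6-dimethylcyclohex-1-en-1-yl)but-2-en-1-ol (racemic) | C/C=C/C(O)C1=CCCCC1(C)C | intermediate
6 | (E)-1-(6,6-dimethylcyclohex-1-en-1-yl)but-2-en-1-one | C/C=C/C(=O)C1=CCCCC1(C)C | intermediate
7 | dimethyl malonate | COC(=O)CC(=O)OC | starting material
8 | dimethyl 2-[(2S)-4-(6,6-dimethylcyclohex-1-en-1-yl)-4-oxobutan-2-yl]propanedioate | COC(=O)C(C(=O)OC)[C@@H](C)CC(=O)C1=CCCCC1(C)C | intermediate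
9 | dimethyl (2S,4aS,8aR)-2,5,5-trimethyl-4-oxooctahydronaphthalene-1,1(2H)-dicarboxylate | COC(=O)C1(C(=O)OC)[C@@H]2CCCC(C)(C)[C@H]2C(=O)C[C@@H]1C | intermediate
10 | dimethyl (2S,4S,4aS,8aR)-4-hydroxy-2,5,5-trimethyloctahydronaphthalene-1,1(2H)-dicarboxylate | COC(=O)C1(C(=O)OC)[C@@H]2CCCC(C)(C)[C@H]2[C@@H](O)C[C@@H]1C | intermediate
11 | dimethyl (2S,8aR)-2,5,5-trimethyl-3,5,6,7,8,8a-hexahydronaphthalene-1,1(2H)-dicarboxylate | COC(=O)C1(C(=O)OC)[C@@H]2CCCC(C)(C)C2=CC[C@@H]1C | intermediate
12 | methyl (1S,2S,8aR)-1-formyl-2,5,5-trimethyl-1,2,3,5,6,7,8,8a-octahydronaphthalene-1-carboxylate | COC(=O)[C@]1(C=O)[C@@H]2CCCC(C)(C)C2=CC[C@@H]1C | intermediate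
13 | 1,2,4,5-tetramethoxybenzene | COc1cc(OC)c(OC)cc1OC | starting material
14 | 2,3,5,6-tetramethoxyphenyllithium | [Li]c1c(OC)c(OC)cc(OC)c1OC | intermediate
15 | methyl (1S,2S,8aR)-1-[hydroxy(2,3,5,6-tetramethoxyphenyl)methyl]-2,5,5-trimethyl-1,2,3,5,6,7,8,8a-octahydronaphthalene-1-carboxylate (C11 epimers) | COC(=O)[C@]1(C(O)c2c(OC)c(OC)cc(OC)c2OC)[C@@H]2CCCC(C)(C)C2=CC[C@@H]1C | intermediate
16 | [(1R,2S,8aR)-1-(hydroxymethyl)-2,5,5-trimethyl-1,2,3,5,6,7,8,8a-octahydronaphthalen-1-yl](2,3,5,6-tetramethoxyphenyl)methanol (C11 epimers) | OC[C@]1(C(O)c2c(OC)c(OC)cc(OC)c2OC)[C@@H]2CCCC(C)(C)C2=CC[C@@H]1C | intermediate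
17 | cyclic thionocarbonate (1,3-dioxane-2-thione) of 16, spiro at C9 (C11 epimers) | S=C1OC[C@@]2([C@@H]3CCCC(C)(C)C3=CC[C@@H]2C)C(O1)c1c(OC)c(OC)cc(OC)c1OC | intermediate
18 | O-alkyl S-tributylstannyl thiocarbonate of alcohol 19 | CCCC[Sn](CCCC)(CCCC)SC(=O)OC[C@]1(Cc2c(OC)c(OC)cc(OC)c2OC)[C@@H]2CCCC(C)(C)C2=CC[C@@H]1C | intermediate
19 | [(1S,2S,8aR)-2,5,5-trimethyl-1-(2,3,5,6-tetramethoxybenzyl)-1,2,3,5,6,7,8,8a-octahydronaphthalen-1-yl]methanol | OC[C@]1(Cc2c(OC)c(OC)cc(OC)c2OC)[C@@H]2CCCC(C)(C)C2=CC[C@@H]1C | intermediate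
20 | (1S,2S,8aR)-2,5,5-trimethyl-1-(2,3,5,6-tetramethoxybenzyl)-1,2,3,5,6,7,8,8a-octahydronaphthalene-1-carbaldehyde | O=C[C@]1(Cc2c(OC)c(OC)cc(OC)c2OC)[C@@H]2CCCC(C)(C)C2=CC[C@@H]1C | intermediate
21 | (E)-hydrazone of aldehyde 20 | N/N=C/[C@]1(Cc2c(OC)c(OC)cc(OC)c2OC)[C@@H]2CCCC(C)(C)C2=CC[C@@H]1C | intermediate
22 | 3-{[(1R,2S,8aS)-1,2,5,5-tetramethyl-1,2,3,5,6,7,8,8a-octahydronaphthalen-1-yl]methyl}-1,2,4,5-tetramethoxybenzene | C[C@]1(Cc2c(OC)c(OC)cc(OC)c2OC)[C@@H]2CCCC(C)(C)C2=CC[C@@H]1C | intermediate
23 | 2,5-dimethoxy-3-{[(1R,2S,8aS)-1,2,5,5-tetramethyl-1,2,3,5,6,7,8,8a-octahydronaphthalen-1-yl]methyl}cyclohexa-2,5-diene-1,4-dione | COC1=CC(=O)C(OC)=C(C[C@@]2(C)[C@@H]3CCCC(C)(C)C3=CC[C@@H]2C)C1=O | intermediate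
24 | 2-hydroxy-5-methoxy-3-{[(1R,2S,8aS)-1,2,5,5-tetramethyl-1,2,3,5,6,7,8,8a-octahydronaphthalen-1-yl]methyl}cyclohexa-2,5-diene-1,4-dione | COC1=CC(=O)C(O)=C(C[C@@]2(C)[C@@H]3CCCC(C)(C)C3=CC[C@@H]2C)C1=O | intermediate
25 | 3-methylbutan-1-amine | CC(C)CCN | starting material
26 | nakijiquinone M, 2-hydroxy-5-[(3-methylbutyl)amino]-3-{[(1R,2S,8aS)-1,2,5,5-tetramethyl-1,2,3,5,6,7,8,8a-octahydronaphthalen-1-yl]methyl}cyclohexa-2,5-diene-1,4-dione | CC(C)CCNC1=CC(=O)C(O)=C(C[C@@]2(C)[C@@H]3CCCC(C)(C)C3=CC[C@@H]2C)C1=O | target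

Total step count: 16. Longest linear sequence: 16 steps (1 → 26). Compounds 3, 7, 13 and 25 enter as purchased.

Steps most likely to fail

1. Step 4.
- Risk: the amine may condense only slowly with the crowded, twisted C6 ketone. An uncatalysed addition could then compete and erode facial control at C8. The second addition may also stall.
- Fallback: C8 is set on the aldehyde instead of the ketone. The fallback sets out from 3 and 7.
- Iminium catalysis with α,α-diphenylprolinol trimethylsilyl ether (the enantiomer that leads to 8S) and benzoic acid in EtOH should give dimethyl 2-[(2S)-4-oxobutan-2-yl]propanedioate F1.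
- The malonate C–H is deprotonated with NaH. Vinyllithium 4, made from 2 as in step 2, then adds to the aldehyde to give dimethyl 2-[(2S)-4-(6,6-dimethylcyclohex-1-en-1-yl)-4-hydroxybutan-2-yl]propanedioate F2.
- Dess–Martin oxidation gives 8, now isolated. DBU in toluene closes ring B, and the route is rejoined at 9.

2. Step 7.
- Risk: the reagent may not discriminate well enough between the two diastereotopic esters. The aluminium hemiacetal may also collapse early, with over-reduction.
- Fallback: C9 is set by C–C bond formation instead of group selection. The fallback sets out from 11.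
- Krapcho demethoxycarbonylation (LiCl, wet DMSO, 160 °C) gives methyl (2S,8aS)-2,5,5-trimethyl-1,2,3,5,6,7,8,8a-octahydronaphthalene-1-carboxylate F3.
- In parallel, 14 is quenched with paraformaldehyde to (2,3,5,6-tetramethoxyphenyl)methanol F4. PBr3 converts it into 3-(bromomethyl)-1,2,4,5-tetramethoxybenzene F5.
- The enolate of F3 (LiN(i-Pr)2, THF/DMPU, −78 → 0 °C) should be benzylated by F5 on the face opposite to the C8 methyl and C1. This gives methyl (1S,2S,8aR)-2,5,5-trimethyl-1-(2,3,5,6-tetramethoxybenzyl)-1,2,3,5,6,7,8,8a-octahydronaphthalene-1-carboxylate F6.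
- LiAlH4 reduces F6, and the route is rejoined at 19.

3. Step 6.
- Risk: the axial C7 proton may be lost in competition with H-5. Ionisation followed by a hydride or methyl shift is also possible.
- Fallback: the alkene position is fixed by the ring closure itself. The fallback sets out from 8, isolated by leaving out DBU in step 4.
- t-BuMe2SiOSO2CF3/Et3N in CH2Cl2 brings about an intramolecular Mukaiyama–Michael closure. It should give dimethyl (2S,8aR)-4-(tert-butyldimethylsilyloxy)-2,5,5-trimethyl-3,5,6,7,8,8a-hexahydronaphthalene-1,1(2H)-dicarboxylate F7.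
- CsF and PhN(SO2CF3)2 in DME trap the enolate as it forms. The product is dimethyl (2S,8aR)-2,5,5-trimethyl-4-(trifluoromethylsulfonyloxy)-3,5,6,7,8,8a-hexahydronaphthalene-1,1(2H)-dicarboxylate F8.
- Reduction with Pd(OAc)2, PPh3, HCO2H and Et3N in DMF at 60 °C rejoins the route at 11.

Further compounds
F1 | step 4 | dimethyl 2-[(2S)-4-oxobutan-2-yl]propanedioate | COC(=O)C(C(=O)OC)[C@@H](C)CC=O
F2 | step 4 | dimethyl 2-[(2S)-4-(6,6-dimethylcyclohex-1-en-1-yl)-4-hydroxybutan-2-yl]propanedioate (carbinol epimers) | COC(=O)C(C(=O)OC)[C@@H](C)CC(O)C1=CCCCC1(C)C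
F3 | step 7 | methyl (2S,8aS)-2,5,5-trimethyl-1,2,3,5,6,7,8,8a-octahydronaphthalene-1-carboxylate (C9 epimers) | COC(=O)C1[C@@H]2CCCC(C)(C)C2=CC[C@@H]1C
F4 | step 7 | (2,3,5,6-tetramethoxyphenyl)methanol | OCc1c(OC)c(OC)cc(OC)c1OC
F5 | step 7 | 3-(bromomethyl)-1,2,4,5-tetramethoxybenzene | BrCc1c(OC)c(OC)cc(OC)c1OC
F6 | step 7 | methyl (1S,2S,8aR)-2,5,5-trimethyl-1-(2,3,5,6-tetramethoxybenzyl)-1,2,3,5,6,7,8,8a-octahydronaphthalene-1-carboxylate | COC(=O)[C@]1(Cc2c(OC)c(OC)cc(OC)c2OC)[C@@H]2CCCC(C)(C)C2=CC[C@@H]1C
F7 | step 6 | dimethyl (2S,8aR)-4-(tert-butyldimethylsilyloxy)-2,5,5-trimethyl-3,5,6,7,8,8a-hexahydronaphthalene-1,1(2H)-dicarboxylate | COC(=O)C1(C(=O)OC)[C@@H]2CCCC(C)(C)C2=C(O[Si](C)(C)C(C)(C)C)C[C@@H]1C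
F8 | step 6 | dimethyl (2S,8aR)-2,5,5-trimethyl-4-(trifluoromethylsulfonyloxy)-3,5,6,7,8,8a-hexahydronaphthalene-1,1(2H)-dicarboxylate | COC(=O)C1(C(=O)OC)[C@@H]2CCCC(C)(C)C2=C(OS(=O)(=O)C(F)(F)F)C[C@@H]1C
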